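(The earlier runs and the new flask are simulated on assumed constants, noise included.)

The east run's target fell from 22.3% at 3.00 min to 9.7% at 5.00 min, and I built my estimate on that fall. Its solid substrate had dropped to 0.3% by 2.00 min, so I read the fall, net of any target still forming, as a pseudo-first-order decay with apparent constant 0.416 min⁻¹.

| flask | solid substrate | first nucleophile | second nucleophile | remark | time |
|---|---|---|---|---|---|
| east | 5 mM | 25 mM | 6 mM | run made earlier |  |
| north-west | 2.5 mM | 25 mM | 6 mM | run made earlier |  |
| south-east | 10 mM | 25 mM | 6 mM | run made earlier |  |
| Monday's | 5.0 mM | 25.0 mM (fed, over 1.0 min) | 6.00 mM | all else is in the flask from the start; the feed brings no volume worth counting | 5.0 min |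
| Wednesday's | 5.0 mM | 25.0 mM | 6.00 mM (in portions, 4, over 1.0 min) | first portion at the start, last at 1.0 min | 5.0 min |
| Saturday's | 5.0 mM | 25.0 mM | 6.00 mM (fed, over 1.0 min) | all else is in the flask from the start; the feed brings no volume worth counting | 5.0 min |
| Thursday's | 5.0 mM | 25.0 mM | 6.00 mM | everything together at the start | 5.0 min |

- east (time / min: target / %, solid substrate / %): 0.667: 7.3, 56.9; 2.00: 24.5, 0.3; 3.00: 22.3, 0; 5.00: 9.7, 0
- north-west (time / min: target / %, solid substrate / %): 0.833: 19.4, 0; 1.50: 27.7, 0.3; 2.50: 21.2, 0; 3.00: 17.0, 0.6
- south-east (time / min: target / %, solid substrate / %): 0.417: 1.6, 85.9; 1.00: 6.4, 69.8; 2.00: 12.6, 48.9; 3.00: 15.9, 28.4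

(each reading ± 0.3 percentage points)

- the flask that comes out highest in amount of target, in percent of the solid substrate charged, or "all alike" when all lie within 1.5 percentage points (Monday's / Wednesday's / Saturday's / Thursday's / all alike)
- target at the end, in percent of the solid substrate charged, Monday's
- target at the end, in percent of the solid substrate charged, Wednesday's
- target at the end, in percent of the solid substrate charged, Saturday's
- target at the end, in percent of the solid substrate charged, Thursday's

- as a solid, counted per litre of solution: solid substrate
- at the start none of the solid substrate is in solution

Thursday's repeated the east charges, so I expected 9.7% there. Over the 4.00 min between the end of the additions and the asked time, a decay at that constant leaves 0.189 of a difference in target; I call this share the memory factor. The constant is net of any target still forming, and a supply common to the flasks cancels in a difference, so I took the memory factor as a high estimate.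

Next I sized the difference. A steady feed and the equal portions both place the mean addition at 0.500 min. Sliding the east run's rise between its first two readings by that much moves target by 6.5 percentage points. The memory factor cuts this to 1.2 points, which is smaller than the margin of 1.5 points. I took that as my ceiling for Monday's shortfall below Thursday's.

The weak link was a constant read from two points of one run, so I read it again from the north-west run, at half the solid substrate. That gave 0.442 min⁻¹, a memory factor of 0.171 and a shift of 1.1 points. The second nucleophile stayed at 6 mM in each earlier run, so the readings gave no size for its feed. I allowed it the same shift upward. Two opposite ceilings reach 2.2 points, more than the margin, so calling the flasks alike was my judgement that neither ceiling would be reached.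

The forecast gave 10.2% for Monday's, 9.8% for Wednesday's, 9.8% for Saturday's and 9.7% for Thursday's, with the verdict all alike because “All four lie within 1.5 points”, whereas I had Monday's below Thursday's.

The flasks gave 9.24% for Monday's, 9.53% for Wednesday's, 9.51% for Saturday's and 9.39% for Thursday's, so the verdict was all alike.

    solid substrate ⇌ starting material, rate k1*(cs1 - [starting material]) while solid is left; crystals form when [starting material] > cs1 (solubility = 3.90 mM, k = 0.0183 s⁻¹)
    first nucleophile + target → over-reaction product (k = 0.620 M⁻¹ s⁻¹)
    intermediate → side product (k = 0.00952 s⁻¹)
    starting material → intermediate (k = 0.0164 s⁻¹)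
    first nucleophile + intermediate → target (k = 246 M⁻¹ s⁻¹)
    second nucleophile + intermediate → other capture product (k = 382 M⁻¹ s⁻¹)

At 1.00 min, Monday's held 11.3% target at the end of its feed, and Wednesday's held 13.8% just before its last addition, a gap of 2.6 points. The memory factor of 0.189, my high estimate, turns that gap into 0.49 points at 5.0 min, and the two flasks finished 0.29 points apart.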